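**Retrosynthetic overview**

1. Target 35 comes from the 15-silyloxylabd-7-ene 30 by desilylation, acetylation, SeO2 oxidation of C17 and Pinnick oxidation. The route rests on the trisubstituted C7=C8 double bond of ring B: both carbons can be carbonyl carbons (C7 an aldehyde, C8 a methyl ketone whose methyl is C17).
2. 30 comes from McMurry closure of ring B at C7=C8 of the 7,8-seco keto aldehyde 28, in which ring A and C5, C9, C10 and C13 are already set.
3. 28 comes from ring A acid 15 (carboxyl carbon = C11) and the C12–C15 phosphonium salt 23 (from dimethyl (R)-methylsuccinate) by Wittig reaction at C11=C12 and hydrogenation.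
4. 15 comes from Ireland–Claisen rearrangement of allylic ester 12 (C9–C10 bond). C10 is set by chirality transfer from the C2–O bond; C9 is set in a boat-like transition state in which the 1-benzyloxyethyl group (later C8/C17) points away from ring A.
5. 12 comes from 2,4,4-trimethylcyclohex-2-enone 1 by CBS reduction, Johnson–Claisen rearrangement (C5), allylic oxidation and a second CBS reduction. Ring A is bought; ring B is the only ring formed, and it is formed last.

Key step: step 19

Remark: atoms are numbered as in labdane (ring A: C1–C5 and C10; ring B: C5–C10) in every intermediate; 1, 3, 9 and 19 are assumed to be purchased as drawn, and the Z alkene of 25 and the C8 carbinol centre are temporary.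

**Route**

Step 1
Reactants: 1 2,4,4-trimethylcyclohex-2-en-1-one
Product: 2 (R)-2,4,4-trimethylcyclohex-2-en-1-ol
Conditions: (S)-2-methyl-CBS-oxazaborolidine (10 mol %), BH3·SMe2, THF, −20 °C; MeOH quench
Reagents that add atoms: none
Why: Corey–Bakshi–Shibata reduction, in which the catalyst binds the enone with the alkenyl side as the large group and delivers hydride to one face, which should set the carbinol centre (labdane C1) as R.

Step 2
Reactants: 2 (R)-2,4,4-trimethylcyclohex-2-en-1-ol; 3 triethyl orthoacetate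
Product: 6 ethyl 2-[(1S)-2,6,6-trimethylcyclohex-2-en-1-yl]acetate, via mixed orthoester 4 (not isolated), via ketene acetal 5 (not isolated)
Conditions: MeC(OEt)3 (5 equiv), EtCO2H (cat.), 140 °C, EtOH distilled off
Reagents that add atoms: none
Why: Johnson–Claisen rearrangement, a suprafacial [3,3] shift that forms the C5–C6 bond on the face that carried the C–O bond, so C5 is set as S by chirality transfer from 2.

Step 3
Reactants: 6 ethyl 2-[(1S)-2,6,6-trimethylcyclohex-2-en-1-yl]acetate
Product: 7 ethyl 2-[(1S)-2,6,6-trimethyl-4-oxocyclohex-2-en-1-yl]acetate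
Conditions: Rh2(cap)4 (dirhodium tetracaprolactamate, 1 mol %), t-BuOOH (70 % aq., 5 equiv), K2CO3, CH2Cl2, rt
Reagents that add atoms: tert-butyl hydroperoxide, CC(C)(C)OO
Why: Allylic C–H oxidation by tert-butylperoxyl radicals, which should convert the only allylic methylene (labdane C2) into the enone, as in the oxidation of α-ionone to 3-oxo-α-ionone, without touching C5.

Step 4
Reactants: 7 ethyl 2-[(1S)-2,6,6-trimethyl-4-oxocyclohex-2-en-1-yl]acetate
Product: 8 ethyl 2-[(1S,4S)-4-hydroxy-2,6,6-trimethylcyclohex-2-en-1-yl]acetate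
Conditions: (R)-2-methyl-CBS-oxazaborolidine (20 mol %), BH3·SMe2, THF, −30 °C; MeOH quench
Reagents that add atoms: none
Why: Corey–Bakshi–Shibata 1,2-reduction under catalyst control (alkenyl side as the large group) should give the 4S carbinol with OH trans to the C5 side arm, the axial C4 methyl group shielding the other face in the same sense, while the ester is inert at this temperature.

Step 5
Reactants: 9 methyl (R)-3-hydroxybutanoate
Product: 10 methyl (R)-3-(benzyloxy)butanoate
Conditions: benzyl 2,2,2-trichloroacetimidate (1.3 equiv), TfOH (5 mol %), cyclohexane/CH2Cl2, rt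
Reagents that add atoms: benzyl 2,2,2-trichloroacetimidate, N=C(OCc1ccccc1)C(Cl)(Cl)Cl
Why: Acid-catalysed O-benzylation with a trichloroacetimidate, which needs no base and so should avoid retro-aldol cleavage or elimination of the β-hydroxy ester and leave the stereocentre alone.

Step 6
Reactants: 10 methyl (R)-3-(benzyloxy)butanoate
Product: 11 (R)-3-(benzyloxy)butanoic acid
Conditions: LiOH, THF/H2O, 0 °C → rt; then 1 M HCl
Reagents that add atoms: lithium hydroxide, [Li+].[OH-]
Why: Saponification, in which hydroxide at low temperature should hydrolyse the methyl ester faster than it eliminates the β-benzyloxy group.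

Step 7
Reactants: 8 ethyl 2-[(1S,4S)-4-hydroxy-2,6,6-trimethylcyclohex-2-en-1-yl]acetate; 11 (R)-3-(benzyloxy)butanoic acid
Product: 12 (1S,4S)-4-(2-ethoxy-2-oxoethyl)-3,5,5-trimethylcyclohex-2-en-1-yl (R)-3-(benzyloxy)butanoate
Conditions: DCC, DMAP (cat.), CH2Cl2, 0 °C → rt
Reagents that add atoms: none
Why: Steglich esterification of the secondary allylic alcohol through the O-acylisourea and acylpyridinium, with no stereocentre involved.

Step 8
Reactants: 12 (1S,4S)-4-(2-ethoxy-2-oxoethyl)-3,5,5-trimethylcyclohex-2-en-1-yl (R)-3-(benzyloxy)butanoate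
Product: 15 (2R,3R)-3-(benzyloxy)-2-[(1S,6S)-6-(2-ethoxy-2-oxoethyl)-1,5,5-trimethylcyclohex-2-en-1-yl]butanoic acid, via bis(silyl ketene acetal) 13 (not isolated), via trimethylsilyl ester 14 (not isolated)
Conditions: LiN(iPr)2 (3 equiv) added to 12 and Me3SiCl (4 equiv) in THF/DMPU (4:1), −78 °C; then rt → 50 °C; 1 M HCl work-up
Reagents that add atoms: chlorotrimethylsilane, C[Si](C)(C)Cl (silyl groups of 13 and 14 only)
Why: Ireland–Claisen rearrangement, in which the (Z)-silyl ketene acetal shifts suprafacially on the face of the C2–O bond (trans to the C5 arm) and so sets C10 by chirality transfer, while the axial C4 methyl group lets nothing lie over ring A, so only the boat-like transition state with the 1-benzyloxyethyl group outside and H9 inside is open and this fixes C9 with the carboxyl carbon as C11; the ethyl ester is only silylated and should return on work-up.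

Step 9
Reactants: 15 (2R,3R)-3-(benzyloxy)-2-[(1S,6S)-6-(2-ethoxy-2-oxoethyl)-1,5,5-trimethylcyclohex-2-en-1-yl]butanoic acid
Product: 17 ethyl 2-[(1S,2S)-2-[(2S,3R)-3-(benzyloxy)-1-hydroxybutan-2-yl]-2,6,6-trimethylcyclohex-3-en-1-yl]acetate, via acyl imidazolide 16 (not isolated)
Conditions: 1,1'-carbonyldiimidazole, THF, rt → 40 °C; then NaBH4, THF/H2O, 0 °C
Reagents that add atoms: 1,1'-carbonyldiimidazole, O=C(n1ccnc1)n1ccnc1 (imidazolyl group of 16 only)
Why: Activation of the acid as its acyl imidazolide followed by borohydride reduction should give the C11 alcohol while the ethyl ester, the benzyl ether and the ring alkene (which borane would attack) are left alone.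

Step 10
Reactants: 17 ethyl 2-[(1S,2S)-2-[(2S,3R)-3-(benzyloxy)-1-hydroxybutan-2-yl]-2,6,6-trimethylcyclohex-3-en-1-yl]acetate
Product: 18 ethyl 2-[(1S,2S)-2-[(2R,3R)-3-(benzyloxy)-1-oxobutan-2-yl]-2,6,6-trimethylcyclohex-3-en-1-yl]acetate
Conditions: Dess–Martin periodinane, CH2Cl2, 0 °C → rt; used crude
Reagents that add atoms: none
Why: Dess–Martin oxidation stops at the aldehyde under nearly neutral conditions, so C9 next to the new aldehyde should keep its configuration.

Step 11
Reactants: 19 dimethyl (R)-2-methylsuccinate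
Product: 20 (R)-2-methylbutane-1,4-diol
Conditions: LiAlH4, THF, 0 °C → reflux; Fieser work-up
Reagents that add atoms: none
Why: Hydride reduction of both esters, which is faster than enolisation, so the stereocentre (later C13) is kept.

Step 12
Reactants: 20 (R)-2-methylbutane-1,4-diol
Product: 21 (R)-4-[(tert-butyldiphenylsilyl)oxy]-2-methylbutan-1-ol
Conditions: t-BuPh2SiCl (1.0 equiv), imidazole, CH2Cl2, −20 °C
Reagents that add atoms: tert-butyl(chloro)diphenylsilane, CC(C)(C)[Si](Cl)(c1ccccc1)c1ccccc1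
Why: Silylation with a bulky chlorosilane should favour the unbranched C4 hydroxyl (later O15) over the β-branched C1 hydroxyl, the regioisomer and the bis-ether being removed by chromatography.

Step 13
Reactants: 21 (R)-4-[(tert-butyldiphenylsilyl)oxy]-2-methylbutan-1-ol
Product: 22 tert-butyl{[(3R)-4-iodo-3-methylbutyl]oxy}diphenylsilane
Conditions: I2, PPh3, imidazole, CH2Cl2, 0 °C → rt
Reagents that add atoms: iodine, II
Why: Appel-type iodination through the alkoxyphosphonium salt, an SN2 displacement at the primary carbon and not at the stereocentre.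

Step 14
Reactants: 22 tert-butyl{[(3R)-4-iodo-3-methylbutyl]oxy}diphenylsilane
Product: 23 {(2R)-4-[(tert-butyldiphenylsilyl)oxy]-2-methylbutyl}triphenylphosphonium iodide
Conditions: PPh3 (1.5 equiv), MeCN, reflux, 48 h
Reagents that add atoms: triphenylphosphine, c1ccc(cc1)P(c1ccccc1)c1ccccc1
Why: SN2 quaternisation of triphenylphosphine by the primary iodide, slow for a β-branched iodide but a standard way to such salts.

Step 15
Reactants: 18 ethyl 2-[(1S,2S)-2-[(2R,3R)-3-(benzyloxy)-1-oxobutan-2-yl]-2,6,6-trimethylcyclohex-3-en-1-yl]acetate; 23 {(2R)-4-[(tert-butyldiphenylsilyl)oxy]-2-methylbutyl}triphenylphosphonium iodide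
Product: 25 ethyl 2-[(1S,2S)-2-[(2R,3R,4Z,6R)-2-(benzyloxy)-8-[(tert-butyldiphenylsilyl)oxy]-6-methyloct-4-en-3-yl]-2,6,6-trimethylcyclohex-3-en-1-yl]acetate, via phosphonium ylide 24 (not isolated)
Conditions: 23, NaN(SiMe3)2 (1.0 equiv), THF, 0 °C; then 18, −78 °C → rt
Reagents that add atoms: none
Why: Wittig olefination, in which the non-stabilised ylide should add to the aldehyde at low temperature faster than it deprotonates C9 or attacks the ester, forming the C11=C12 bond mainly as the Z alkene, whose geometry is removed in step 16.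

Step 16
Reactants: 25 ethyl 2-[(1S,2S)-2-[(2R,3R,4Z,6R)-2-(benzyloxy)-8-[(tert-butyldiphenylsilyl)oxy]-6-methyloct-4-en-3-yl]-2,6,6-trimethylcyclohex-3-en-1-yl]acetate
Product: 26 ethyl 2-[(1S,2S)-2-[(2R,3R,6S)-8-[(tert-butyldiphenylsilyl)oxy]-2-hydroxy-6-methyloctan-3-yl]-2,6,6-trimethylcyclohexyl]acetate
Conditions: H2 (4 atm), Pd(OH)2/C, EtOAc, rt
Reagents that add atoms: none
Why: Catalytic hydrogenation should saturate the C11=C12 and C1=C2 alkenes (no new stereocentre) and cleave the benzyl ether by hydrogenolysis in the same operation, while the silyl ether and the ester are stable.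

Step 17
Reactants: 26 ethyl 2-[(1S,2S)-2-[(2R,3R,6S)-8-[(tert-butyldiphenylsilyl)oxy]-2-hydroxy-6-methyloctan-3-yl]-2,6,6-trimethylcyclohexyl]acetate
Product: 27 2-[(1S,2S)-2-[(2R,3R,6S)-8-[(tert-butyldiphenylsilyl)oxy]-2-hydroxy-6-methyloctan-3-yl]-2,6,6-trimethylcyclohexyl]ethan-1-ol
Conditions: LiAlH4, THF, 0 °C
Reagents that add atoms: none
Why: Hydride reduction of the ethyl ester to the C7 alcohol, the tert-butyldiphenylsilyl ether being stable to LiAlH4 at 0 °C.

Step 18
Reactants: 27 2-[(1S,2S)-2-[(2R,3R,6S)-8-[(tert-butyldiphenylsilyl)oxy]-2-hydroxy-6-methyloctan-3-yl]-2,6,6-trimethylcyclohexyl]ethan-1-ol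
Product: 28 2-[(1S,2S)-2-[(3R,6S)-8-[(tert-butyldiphenylsilyl)oxy]-6-methyl-2-oxooctan-3-yl]-2,6,6-trimethylcyclohexyl]acetaldehyde
Conditions: Dess–Martin periodinane (3 equiv), CH2Cl2, 0 °C → rt; used at once
Reagents that add atoms: none
Why: Dess–Martin oxidation of the primary alcohol to the C7 aldehyde and of the secondary alcohol to the C8 methyl ketone under non-basic conditions, so C9 next to the ketone should not epimerise.

Step 19
Reactants: 28 2-[(1S,2S)-2-[(3R,6S)-8-[(tert-butyldiphenylsilyl)oxy]-6-methyl-2-oxooctan-3-yl]-2,6,6-trimethylcyclohexyl]acetaldehyde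
Product: 30 tert-butyl{[(5S,9S,10S,13S)-labd-7-en-15-yl]oxy}diphenylsilane, via titanium 7,8-diolate 29 (not isolated)
Conditions: TiCl3(DME)1.5 (8 equiv), Zn(Cu) (25 equiv), DME, reflux 2 h; then 28 by syringe pump over 30 h (final concentration about 3 mM), reflux; filtration through Florisil
Reagents that add atoms: titanium trichloride, Cl[Ti](Cl)Cl (titanium of 29 only)
Why: Low-valent (formally zerovalent) titanium made from TiCl3 and Zn(Cu) gives one electron to each carbonyl group, the two ketyl radicals couple on the metal to the titanium 7,8-diolate 29, and the strong Ti–O bonds then drive loss of both oxygens to leave the C7=C8 alkene. This is the intramolecular McMurry coupling of a keto aldehyde, a known reaction type. Ring B is closed as a six-membered carbocycle by joining the two carbonyl carbons C7 and C8 of a 1,6-dicarbonyl compound head to head. No stereocentre is created; C5, C9, C10 and C13 are carried through unchanged. The step needs cyclisation to win over intermolecular coupling, which slow addition at high dilution and the two trans arms on ring A (holding C7 and C8 close) should secure. It also needs the alkene to stay at C7=C8 and C9 not to epimerise, which the positions of the two carbonyl groups and the non-basic, aprotic reducing medium should secure.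

Step 20
Reactants: 30 tert-butyl{[(5S,9S,10S,13S)-labd-7-en-15-yl]oxy}diphenylsilane
Product: 31 (5S,9S,10S,13S)-labd-7-en-15-ol
Conditions: Bu4NF, THF, rt; aq. NH4Cl work-up
Reagents that add atoms: none
Why: Fluoride cleavage of the silyl ether, driven by the Si–F bond, with the trisubstituted alkene inert.

Step 21
Reactants: 31 (5S,9S,10S,13S)-labd-7-en-15-ol
Product: 32 (5S,9S,10S,13S)-labd-7-en-15-yl acetate
Conditions: Ac2O, pyridine, DMAP (cat.), CH2Cl2, rt
Reagents that add atoms: acetic anhydride, CC(=O)OC(C)=O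
Why: Acylation of the primary alcohol through the acylpyridinium ion, placing the acetate of the target before the oxidations.

Step 22
Reactants: 32 (5S,9S,10S,13S)-labd-7-en-15-yl acetate
Product: 34 (5S,9R,10S,13S)-17-oxolabd-7-en-15-yl acetate, via allylic alcohol 33 (not isolated)
Conditions: SeO2 (2 equiv), 1,4-dioxane/H2O (50:1), 80 °C
Reagents that add atoms: selenium dioxide, O=[Se]=O
Why: Selenium dioxide allylic oxidation (ene reaction, then [2,3] shift) attacks at the more substituted end of the C7=C8 alkene, where the C17 methyl should be preferred over the hindered C9 methine, and the allylic alcohol 33 is oxidised on to the enal with the alkene kept at C7=C8.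

Step 23
Reactants: 34 (5S,9R,10S,13S)-17-oxolabd-7-en-15-yl acetate
Product: 35 (5S,9R,10S,13S)-15-acetoxylabd-7-en-17-oic acid
Conditions: NaClO2, NaH2PO4, 2-methylbut-2-ene, t-BuOH/H2O, rt
Reagents that add atoms: sodium chlorite, [Na+].[O-]Cl=O
Why: Pinnick oxidation should convert the enal into the acid without touching the alkene or the acetate, the scavenger alkene removing hypochlorous acid.

**Compound list**

1 | 2,4,4-trimethylcyclohex-2-en-1-one | CC1=CC(C)(C)CCC1=O | starting material
2 | (R)-2,4,4-trimethylcyclohex-2-en-1-ol | CC1=CC(C)(C)CC[C@H]1O | intermediate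
3 | triethyl orthoacetate | CCOC(C)(OCC)OCC | starting material
4 | mixed orthoester: (R)-2,4,4-trimethylcyclohex-2-en-1-yl diethyl orthoacetate | CC1=CC(C)(C)CC[C@H]1OC(C)(OCC)OCC | intermediate
5 | ketene acetal: 1-ethoxyvinyl (R)-2,4,4-trimethylcyclohex-2-en-1-yl ether | CC1=CC(C)(C)CC[C@H]1OC(=C)OCC | intermediate
6 | ethyl 2-[(1S)-2,6,6-trimethylcyclohex-2-en-1-yl]acetate | CCOC(=O)C[C@@H]1C(C)=CCCC1(C)C | intermediate
7 | ethyl 2-[(1S)-2,6,6-trimethyl-4-oxocyclohex-2-en-1-yl]acetate | CCOC(=O)C[C@@H]1C(C)=CC(=O)CC1(C)C | intermediate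
8 | ethyl 2-[(1S,4S)-4-hydroxy-2,6,6-trimethylcyclohex-2-en-1-yl]acetate (OH trans to the side arm) | CCOC(=O)C[C@@H]1C(C)=C[C@@H](O)CC1(C)C | intermediate
9 | methyl (R)-3-hydroxybutanoate | C[C@@H](O)CC(=O)OC | starting material
10 | methyl (R)-3-(benzyloxy)butanoate | C[C@@H](OCc1ccccc1)CC(=O)OC | intermediate
11 | (R)-3-(benzyloxy)butanoic acid | C[C@@H](OCc1ccccc1)CC(=O)O | intermediate
12 | (1S,4S)-4-(2-ethoxy-2-oxoethyl)-3,5,5-trimethylcyclohex-2-en-1-yl (R)-3-(benzyloxy)butanoate | CCOC(=O)C[C@@H]1C(C)=C[C@@H](OC(=O)C[C@@H](C)OCc2ccccc2)CC1(C)C | intermediate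
13 | bis(trimethylsilyl ketene acetal) of 12, Z at the C9=C11 ketene acetal (OSiMe3 cis to C8) | CCOC(O[Si](C)(C)C)=C[C@@H]1C(C)=C[C@@H](O/C(O[Si](C)(C)C)=C/[C@@H](C)OCc2ccccc2)CC1(C)C | intermediate
14 | trimethylsilyl ester of 15 with the C7 ester still as its silyl ketene acetal | C[Si](C)(C)OC(=O)[C@@H]([C@@H](C)OCc2ccccc2)[C@@]1(C)C=CCC(C)(C)[C@@H]1C=C(OCC)O[Si](C)(C)C | intermediate
15 | (2R,3R)-3-(benzyloxy)-2-[(1S,6S)-6-(2-ethoxy-2-oxoethyl)-1,5,5-trimethylcyclohex-2-en-1-yl]butanoic acid | OC(=O)[C@@H]([C@@H](C)OCc2ccccc2)[C@@]1(C)C=CCC(C)(C)[C@@H]1CC(=O)OCC | intermediate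
16 | acyl imidazolide of 15 | O=C(n1ccnc1)[C@@H]([C@@H](C)OCc2ccccc2)[C@@]1(C)C=CCC(C)(C)[C@@H]1CC(=O)OCC | intermediate
17 | ethyl 2-[(1S,2S)-2-[(2S,3R)-3-(benzyloxy)-1-hydroxybutan-2-yl]-2,6,6-trimethylcyclohex-3-en-1-yl]acetate | OC[C@@H]([C@@H](C)OCc2ccccc2)[C@@]1(C)C=CCC(C)(C)[C@@H]1CC(=O)OCC | intermediate
18 | ethyl 2-[(1S,2S)-2-[(2R,3R)-3-(benzyloxy)-1-oxobutan-2-yl]-2,6,6-trimethylcyclohex-3-en-1-yl]acetate | O=C[C@@H]([C@@H](C)OCc2ccccc2)[C@@]1(C)C=CCC(C)(C)[C@@H]1CC(=O)OCC | intermediate
19 | dimethyl (R)-2-methylsuccinate | COC(=O)C[C@@H](C)C(=O)OC | starting material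
20 | (R)-2-methylbutane-1,4-diol | OCC[C@@H](C)CO | intermediate
21 | (R)-4-[(tert-butyldiphenylsilyl)oxy]-2-methylbutan-1-ol | CC(C)(C)[Si](c1ccccc1)(c1ccccc1)OCC[C@@H](C)CO | intermediate
22 | tert-butyl{[(3R)-4-iodo-3-methylbutyl]oxy}diphenylsilane | CC(C)(C)[Si](c1ccccc1)(c1ccccc1)OCC[C@@H](C)CI | intermediate
23 | {(2R)-4-[(tert-butyldiphenylsilyl)oxy]-2-methylbutyl}triphenylphosphonium iodide | CC(C)(C)[Si](c1ccccc1)(c1ccccc1)OCC[C@@H](C)C[P+](c1ccccc1)(c1ccccc1)c1ccccc1.[I-] | intermediate
24 | phosphonium ylide from 23 | CC(C)(C)[Si](c1ccccc1)(c1ccccc1)OCC[C@@H](C)C=P(c1ccccc1)(c1ccccc1)c1ccccc1 | intermediate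
25 | ethyl 2-[(1S,2S)-2-[(2R,3R,4Z,6R)-2-(benzyloxy)-8-[(tert-butyldiphenylsilyl)oxy]-6-methyloct-4-en-3-yl]-2,6,6-trimethylcyclohex-3-en-1-yl]acetate | CC(C)(C)[Si](c1ccccc1)(c1ccccc1)OCC[C@@H](C)/C=C\[C@@H]([C@@H](C)OCc2ccccc2)[C@@]1(C)C=CCC(C)(C)[C@@H]1CC(=O)OCC | intermediate
26 | ethyl 2-[(1S,2S)-2-[(2R,3R,6S)-8-[(tert-butyldiphenylsilyl)oxy]-2-hydroxy-6-methyloctan-3-yl]-2,6,6-trimethylcyclohexyl]acetate | CC(C)(C)[Si](c1ccccc1)(c1ccccc1)OCC[C@@H](C)CC[C@@H]([C@@H](C)O)[C@@]1(C)CCCC(C)(C)[C@@H]1CC(=O)OCC | intermediate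
27 | 2-[(1S,2S)-2-[(2R,3R,6S)-8-[(tert-butyldiphenylsilyl)oxy]-2-hydroxy-6-methyloctan-3-yl]-2,6,6-trimethylcyclohexyl]ethan-1-ol | CC(C)(C)[Si](c1ccccc1)(c1ccccc1)OCC[C@@H](C)CC[C@@H]([C@@H](C)O)[C@@]1(C)CCCC(C)(C)[C@@H]1CCO | intermediate
28 | 2-[(1S,2S)-2-[(3R,6S)-8-[(tert-butyldiphenylsilyl)oxy]-6-methyl-2-oxooctan-3-yl]-2,6,6-trimethylcyclohexyl]acetaldehyde (7,8-seco keto aldehyde; 5S,9R,10S,13S) | CC(C)(C)[Si](c1ccccc1)(c1ccccc1)OCC[C@@H](C)CC[C@@H](C(C)=O)[C@@]1(C)CCCC(C)(C)[C@@H]1CC=O | intermediate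
29 | titanium 7,8-diolate of the ring-closed pinacol (C7 and C8 unassigned) | CC(C)(C)[Si](c1ccccc1)(c1ccccc1)OCC[C@@H](C)CC[C@H]1C2(C)O[Ti]OC2C[C@H]2C(C)(C)CCC[C@]12C | intermediate
30 | tert-butyl{[(5S,9S,10S,13S)-labd-7-en-15-yl]oxy}diphenylsilane | CC(C)(C)[Si](c1ccccc1)(c1ccccc1)OCC[C@@H](C)CC[C@H]1C(C)=CC[C@H]2C(C)(C)CCC[C@]12C | intermediate
31 | (5S,9S,10S,13S)-labd-7-en-15-ol | OCC[C@@H](C)CC[C@H]1C(C)=CC[C@H]2C(C)(C)CCC[C@]12C | intermediate
32 | (5S,9S,10S,13S)-labd-7-en-15-yl acetate | CC(=O)OCC[C@@H](C)CC[C@H]1C(C)=CC[C@H]2C(C)(C)CCC[C@]12C | intermediate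
33 | (5S,9R,10S,13S)-17-hydroxylabd-7-en-15-yl acetate | CC(=O)OCC[C@@H](C)CC[C@H]1C(CO)=CC[C@H]2C(C)(C)CCC[C@]12C | intermediate
34 | (5S,9R,10S,13S)-17-oxolabd-7-en-15-yl acetate | CC(=O)OCC[C@@H](C)CC[C@H]1C(C=O)=CC[C@H]2C(C)(C)CCC[C@]12C | intermediate
35 | (5S,9R,10S,13S)-15-acetoxylabd-7-en-17-oic acid (H5 alpha, H9 alpha, C20 methyl beta) | CC(=O)OCC[C@@H](C)CC[C@H]1C(C(=O)O)=CC[C@H]2C(C)(C)CCC[C@]12C | target

**Step count and risks**

Total step count: 23 steps. Longest linear sequence: 17 steps (steps 1–4, 7–10 and 15–23); steps 5–6 and 11–14 make the two side fragments.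

The three steps most likely to fail:

1. Step 19 (McMurry closure). The keto aldehyde may couple between molecules or stop at the pinacol stage, and the titanium salts may promote aldol condensation between C6 and C8 before coupling. Fallback: set out from 28 and methylenate both carbonyl groups with Zn/CH2Br2/TiCl4 (non-basic Lombardo–Takai conditions) to the 7,8-seco diene F1. Ring-closing metathesis of F1 with the second-generation Grubbs catalyst (CH2Cl2, 40 °C) would then close ring B at the same C7=C8 bond with loss of ethene and come back to the route at 30.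

2. Step 8 (Ireland–Claisen rearrangement). The ester enolate may lose benzyl oxide by β-elimination before it is silylated, or ketene acetal geometry may be poorly controlled and erode the C9 configuration. Fallback: set out from 8 and acetoacetylate it with 2,2,6-trimethyl-4H-1,3-dioxin-4-one (toluene, 110 °C) to the acetoacetate F2. Asymmetric hydrogenation of the ketone with RuCl2[(R)-BINAP] would give the (R)-3-hydroxybutanoate F3. Treatment of F3 with LiN(iPr)2 (3.5 equiv) would give a lithium-chelated β-oxido enolate, which has no leaving group and whose geometry is fixed by the chelate; silylation and warming would then give the hydroxy acid F4. O-Benzylation of the dianion of F4 (NaH, BnBr, THF/DMF; the alkoxide reacts before the carboxylate) comes back to the route at 15.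

3. Step 15 (Wittig olefination). The β-branched ylide may add too slowly to the hindered aldehyde, so that enolisation (epimerisation at C9) or β-elimination of benzyl oxide takes over. Fallback: set out from 18 and add the Grignard reagent made from iodide 22 (Mg, THF) at −78 °C to give the C11 carbinol F5. F5 would be converted into the xanthate F6 (NaH, CS2, MeI) and reduced by Barton–McCombie deoxygenation (Bu3SnH, AIBN, toluene, 80 °C) to the saturated benzyl ether F7. F7 under the conditions of step 16 comes back to the route at 26.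

**Further compounds**

F1 | step 19 | tert-butyl{[(3S,6S)-3-methyl-7-methylidene-6-[(1R,2S)-1,3,3-trimethyl-2-(prop-2-en-1-yl)cyclohexyl]octyl]oxy}diphenylsilane (7,8-seco diene) | CC(C)(C)[Si](c1ccccc1)(c1ccccc1)OCC[C@@H](C)CC[C@@H](C(C)=C)[C@@]1(C)CCCC(C)(C)[C@@H]1CC=C
F2 | step 8 | (1S,4S)-4-(2-ethoxy-2-oxoethyl)-3,5,5-trimethylcyclohex-2-en-1-yl 3-oxobutanoate | CCOC(=O)C[C@@H]1C(C)=C[C@@H](OC(=O)CC(C)=O)CC1(C)C
F3 | step 8 | (1S,4S)-4-(2-ethoxy-2-oxoethyl)-3,5,5-trimethylcyclohex-2-en-1-yl (R)-3-hydroxybutanoate | CCOC(=O)C[C@@H]1C(C)=C[C@@H](OC(=O)C[C@@H](C)O)CC1(C)C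
F4 | step 8 | (2R,3R)-2-[(1S,6S)-6-(2-ethoxy-2-oxoethyl)-1,5,5-trimethylcyclohex-2-en-1-yl]-3-hydroxybutanoic acid | OC(=O)[C@@H]([C@@H](C)O)[C@@]1(C)C=CCC(C)(C)[C@@H]1CC(=O)OCC
F5 | step 15 | C11 carbinol (C11 epimers): 11-hydroxy analogue of F7 | CC(C)(C)[Si](c1ccccc1)(c1ccccc1)OCC[C@@H](C)CC(O)[C@@H]([C@@H](C)OCc2ccccc2)[C@@]1(C)C=CCC(C)(C)[C@@H]1CC(=O)OCC
F6 | step 15 | S-methyl xanthate of F5 | CC(C)(C)[Si](c1ccccc1)(c1ccccc1)OCC[C@@H](C)CC(OC(=S)SC)[C@@H]([C@@H](C)OCc2ccccc2)[C@@]1(C)C=CCC(C)(C)[C@@H]1CC(=O)OCC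
F7 | step 15 | ethyl 2-[(1S,2S)-2-[(2R,3R,6S)-2-(benzyloxy)-8-[(tert-butyldiphenylsilyl)oxy]-6-methyloctan-3-yl]-2,6,6-trimethylcyclohex-3-en-1-yl]acetate | CC(C)(C)[Si](c1ccccc1)(c1ccccc1)OCC[C@@H](C)CC[C@@H]([C@@H](C)OCc2ccccc2)[C@@]1(C)C=CCC(C)(C)[C@@H]1CC(=O)OCC
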